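1. The rate constants are unknown to us, so we read this flask from two runs made at the same gas level.

| flask | substrate | gas | remark | time |
|---|---|---|---|---|
| midnight | 16 mM (fed, over 4.0 h) | 14 mM (held) | run made earlier |  |
| dawn | 36 mM (fed, over 4.0 h) | 14 mM (held) | run made earlier |  |
| flask | 24 mM (fed, over 4.0 h) | 14 mM (held) |  | 5.0 h |

| run | time / h | target / % | side product / % |
|---|---|---|---|
| midnight | 0.500 | 0 | 0.1 |
| midnight | 1.50 | 0.9 | 0.4 |
| midnight | 3.00 | 12.8 | 5.6 |
| midnight | 4.00 | 23.4 | 10.6 |
| midnight | 6.00 | 44.4 | 19.2 |
| dawn | 0.500 | 0.5 | 0 |
| dawn | 0.833 | 0.2 | 0.1 |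
| dawn | 1.50 | 1.9 | 0.6 |
| dawn | 3.00 | 11.6 | 5.2 |
| dawn | 6.00 | 42.4 | 18.6 |

(scatter of a reading: 0.5 percentage points)

- at the start none of reagent is dissolved
- steps under discussion: adduct -> target; gas <-> reagent; substrate + reagent <-> adduct; adduct -> side product
- percentages count the whole charge, also what has not yet gone in

1. amount of target in the flask at 5.0 h, in percent of the substrate charged
2. amount of side product in the flask at 5.0 h, in percent of the substrate charged
3. amount of adduct in the flask at 5.0 h, in percent of the substrate charged
4. concentration of reagent at 5.0 h, in mM

2. First, the lag. At 1.50 h the midnight run holds 1.30 % of products together, and that moment comes sooner than the end of the feed.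

3. Next: the feed, done at 4.0 h. From 3.00 h to 6.00 h the midnight run makes products at a pace of one charge per 6.64 h. In that run substrate goes in faster than products come out, so material piles up in between: 66.0 % of the charge at 4.00 h.

4. Then the two products. We carry the target share (a selectivity), target divided by target plus side product: 0.698 in the midnight run and 0.695 in the dawn run, both at 6.00 h.

5. Our reckoning for this flask at 5.0 h: the midpoint of the midnight readings at 4.00 h and 6.00 h, taken over to this flask, gives 48.8 % of products, so 34.1 % target and 14.7 % side product. The remaining 51.2 % is substrate plus adduct, and the readings give neither of these.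

6. The forecast gives 33.5 % target, 14.7 % side product, 24 % adduct and 5 mM reagent, and it warns: “Reagent's absolute level is poorly determined”.

7. The flask gives 34.1 % target, 15.0 % side product, 31.4 % adduct and 11.9 mM reagent.

    adduct → target (k = 0.00590 min⁻¹)
    gas ⇌ reagent, rate k2*(csat - [reagent]) (kL = 0.0290 min⁻¹)
    substrate + reagent ⇌ adduct (K = 400 M⁻¹, k = 1.20 M⁻¹ min⁻¹)
    adduct → side product (k = 0.00260 min⁻¹)

8. The forecast holds for the two products and parts from the flask on adduct and reagent. At 1.70 h adduct in this flask falls back more slowly than it goes on, at 0.35 of that rate. At 5.0 h this flask holds 31.4 % adduct beside 19.5 % substrate, and its target share is 0.695. At 5.00 h the flask with 96 mM of substrate has reagent at 6.32 mM, and our share times its products gives 25.9 % target, against the 25.8 % that flask holds.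

The data stem from a simulated flask for an exercise.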